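**Retrosynthetic overview** (ring A = the diol ring, ring B = the bromohydrin ring)

1. Target ⇐ ketone 18 by Takai–Lombardo methylenation of the linking carbonyl ⇐ diketone 17 by hydroxyl-directed reduction of the ring A ketone.
2. Key disconnection: the CO–CH2 bond between the halves, made by Giese addition of an acyl radical (from the aldehyde C–H of ring B fragment 15) to the exo-methylene ketone 7 of ring A. The two stereocentres flanking the new 1,4-diketone are then set by equilibration.
3. Ring A is not built. Its carbocycle comes from 6-methylcyclohex-2-en-1-one by Rh-catalysed isopropenyl addition, α-hydroxylation and α-methylenation.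
4. Ring B is the only ring formed, at the start of its branch, by Diels–Alder reaction of 2-methoxybuta-1,3-diene with acrylonitrile. Enantioselective α-bromination, methyl addition (cis-bromohydrin) and nitrile-to-aldehyde reduction follow.

Assumption: (S)-BINAP is taken to give the 5S ketone 3; if the facial sense is the other way, the mirror-image ligand is used. The imidazolidine catalyst is defined as the enantiomer that gives the 3R bromide 12.

**Step 1**
Reactants: 1 6-methylcyclohex-2-en-1-one (racemic); 2 potassium trifluoro(prop-1-en-2-yl)borate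
Product: 3 (5S)-2-methyl-5-(prop-1-en-2-yl)cyclohexan-1-one (mixture of C2 epimers)
Conditions: [Rh(cod)2]PF6 (3 mol %; cod = cycloocta-1,5-diene), (S)-BINAP (3.3 mol %), toluene/H2O 20:1, 105 °C
Reagents that add atoms: none
Why: Rhodium-catalysed asymmetric 1,4-addition of an alkenyltrifluoroborate (Hayashi–Miyaura reaction), in which the ligand sets C5 as S on both enantiomers of 1 because the C2 methyl centre is remote from the reacting carbon and is erased in step 2.

**Step 2**
Reactants: 3 (5S)-2-methyl-5-(prop-1-en-2-yl)cyclohexan-1-one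
Product: 5 (2R,5S)-2-hydroxy-2-methyl-5-(prop-1-en-2-yl)cyclohexan-1-one, via tertiary hydroperoxide 4 (not isolated)
Conditions: KOtBu (1.5 equiv), O2 (1 atm), P(OEt)3 (1.5 equiv), THF/tBuOH 3:1, −20 °C; aq. NH4Cl
Reagents that add atoms: dioxygen, O=O
Why: Enolate autoxidation with in situ phosphite reduction (Gardner α-hydroxylation) goes through the more substituted enolate, and oxygen bonds axially to its half-chair, which puts the new hydroxyl cis to the equatorial isopropenyl group (2R; about 5:1 expected, minor epimer removed by chromatography).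

**Step 3**
Reactants: 5 (2R,5S)-2-hydroxy-2-methyl-5-(prop-1-en-2-yl)cyclohexan-1-one
Product: 7 (2R,5R)-2-hydroxy-2-methyl-6-methylidene-5-(prop-1-en-2-yl)cyclohexan-1-one, via Mannich base 6 (not isolated)
Conditions: (CH2O)n (3 equiv), N-methylanilinium trifluoroacetate (1.5 equiv), THF, 65 °C
Reagents that add atoms: formaldehyde (as paraformaldehyde), C=O
Why: Mannich condensation followed by loss of N-methylaniline (direct α-methylenation of a ketone) can only occur at C6, the one enolisable carbon, and touches neither stereocentre (the C5 descriptor changes from S to R only because the priorities change).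

**Step 4**
Reactants: 8 2-methoxybuta-1,3-diene; 9 acrylonitrile
Product: 11 4-oxocyclohexane-1-carbonitrile, via enol ether cycloadduct 10 (not isolated)
Conditions: toluene, hydroquinone (1 mol %), 120 °C, sealed tube; then 1 M HCl, THF, 23 °C
Reagents that add atoms: water, O
Why: Diels–Alder cycloaddition of a 2-alkoxydiene gives the 1,4-("para") adduct and acid hydrolysis of the enol ether unmasks the achiral keto nitrile, so no stereocentre is set here.

**Step 5**
Reactants: 11 4-oxocyclohexane-1-carbonitrile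
Product: 12 (3R)-3-bromo-4-oxocyclohexane-1-carbonitrile (mixture of C1 epimers)
Conditions: trans-4,5-diphenylimidazolidine (20 mol %; enantiomer chosen for (3R)-12), PhCO2H (20 mol %), 4,4-dibromo-2,6-di-tert-butylcyclohexa-2,5-dien-1-one (1.05 equiv), THF, −30 °C
Reagents that add atoms: 4,4-dibromo-2,6-di-tert-butylcyclohexa-2,5-dien-1-one, CC(C)(C)C1=CC(Br)(Br)C=C(C(C)(C)C)C1=O
Why: Enamine-catalysed enantioselective α-bromination desymmetrises the ketone, the C2-symmetric amine exposing one face of either enamine so that the C–Br carbon is formed as R, while the nitrile-bearing carbon is left as a mixture that is corrected in step 8.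

**Step 6**
Reactants: 12 (3R)-3-bromo-4-oxocyclohexane-1-carbonitrile
Product: 13 (3R,4S)-3-bromo-4-hydroxy-4-methylcyclohexane-1-carbonitrile (mixture of C1 epimers)
Conditions: MeMgBr (1.5 equiv), CeCl3 (1.5 equiv), THF, −78 °C; aq. NH4Cl at −78 °C
Reagents that add atoms: methylmagnesium bromide, C[Mg]Br
Why: Organocerium 1,2-addition to an α-bromo ketone follows the Cornforth–Felkin model, methyl entering anti to the C–Br bond, which gives the cis-bromohydrin (4S), the classical outcome for 2-halocyclohexanones; the nitrile is inert at −78 °C and the cold quench prevents semipinacol rearrangement.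

**Step 7**
Reactants: 13 (3R,4S)-3-bromo-4-hydroxy-4-methylcyclohexane-1-carbonitrile
Product: 15 (3R,4S)-3-bromo-4-hydroxy-4-methylcyclohexane-1-carbaldehyde (mixture of C1 epimers), via aldimine 14 (not isolated)
Conditions: iBu2AlH (2.5 equiv), CH2Cl2, −78 °C; then 1 M HCl, 0 °C
Reagents that add atoms: water, O
Why: Partial reduction of the nitrile by iBu2AlH stops at the N-aluminated aldimine, which acid hydrolysis turns into the aldehyde without touching the bromide or the stereocentres at C3 and C4.

**Step 8**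
Reactants: 15 (3R,4S)-3-bromo-4-hydroxy-4-methylcyclohexane-1-carbaldehyde (1.5 equiv); 7 (2R,5R)-2-hydroxy-2-methyl-6-methylidene-5-(prop-1-en-2-yl)cyclohexan-1-one (1.0 equiv)
Product: 17 (2R,5S,6R)-6-{2-[(1R,3R,4S)-3-bromo-4-hydroxy-4-methylcyclohexyl]-2-oxoethyl}-2-hydroxy-2-methyl-5-(prop-1-en-2-yl)cyclohexan-1-one, via epimeric diketone 16 (not isolated)
Conditions: (nBu4N)4[W10O32] (2 mol %), MeCN, 390 nm LEDs, 15 °C, Ar; then DBU (0.2 equiv), CH2Cl2, 23 °C
Reagents that add atoms: none
Why: Photocatalytic hydrogen-atom abstraction from the aldehyde C–H gives an acyl radical that adds to the exocyclic methylene of 7 (Giese-type hydroacylation, closed by back hydrogen transfer), and DBU then equilibrates the two epimerisable carbons flanking the new 1,4-diketone so that the side chain on ring A sits trans to isopropenyl (6R, both equatorial) and the acyl group on ring B sits equatorial, cis to bromine (1R, with methyl and bromine also equatorial).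

**Step 9**
Reactants: 17 (2R,5S,6R)-6-{2-[(1R,3R,4S)-3-bromo-4-hydroxy-4-methylcyclohexyl]-2-oxoethyl}-2-hydroxy-2-methyl-5-(prop-1-en-2-yl)cyclohexan-1-one
Product: 18 1-[(1R,3R,4S)-3-bromo-4-hydroxy-4-methylcyclohexyl]-2-[(1R,2R,3R,6S)-2,3-dihydroxy-3-methyl-6-(prop-1-en-2-yl)cyclohexyl]ethan-1-one
Conditions: Me4NBH(OAc)3 (5 equiv), MeCN/AcOH 1:1, −20 °C
Reagents that add atoms: none
Why: Hydroxyl-directed reduction (Saksena–Evans internal hydride delivery), in which the axial tertiary hydroxyl of ring A binds boron and passes hydride to the neighbouring carbonyl on its own face, gives the trans-diaxial diol (new carbinol R, hydroxyl cis to the side chain), while the linking ketone has no hydroxyl within reach and stays.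

**Step 10**
Reactants: 18 1-[(1R,3R,4S)-3-bromo-4-hydroxy-4-methylcyclohexyl]-2-[(1R,2R,3R,6S)-2,3-dihydroxy-3-methyl-6-(prop-1-en-2-yl)cyclohexyl]ethan-1-one
Product: 19 (1R,2R,3R,4S)-3-{2-[(1R,3R,4S)-3-bromo-4-hydroxy-4-methylcyclohexyl]prop-2-en-1-yl}-1-methyl-4-(prop-1-en-2-yl)cyclohexane-1,2-diol
Conditions: Zn dust, CH2Br2, TiCl4, THF, 5 °C (reagent pre-formed, excess); then 18 in CH2Cl2, 0 → 23 °C
Reagents that add atoms: dibromomethane, BrCBr
Why: Takai–Lombardo methylenation converts the remaining ketone into the 1,1-disubstituted alkene under non-basic conditions, so the epimerisable carbon of ring B, the secondary bromide and the free hydroxyls are preserved.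

**Compound list**

1 | 6-methylcyclohex-2-en-1-one (racemic) | CC1CCC=CC1=O | starting material
2 | potassium trifluoro(prop-1-en-2-yl)borate | [K+].CC(=C)[B-](F)(F)F | starting material
3 | (5S)-2-methyl-5-(prop-1-en-2-yl)cyclohexan-1-one (C2 epimers) | CC1CC[C@H](C(C)=C)CC1=O | intermediate
4 | (2R,5S)-2-hydroperoxy-2-methyl-5-(prop-1-en-2-yl)cyclohexan-1-one | C1[C@@H](C(=C)C)CC[C@@](C)(OO)C1=O | intermediate
5 | (2R,5S)-2-hydroxy-2-methyl-5-(prop-1-en-2-yl)cyclohexan-1-one | C1[C@@H](C(=C)C)CC[C@@](C)(O)C1=O | intermediate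
6 | (2R,5S)-2-hydroxy-2-methyl-6-[(N-methylanilino)methyl]-5-(prop-1-en-2-yl)cyclohexan-1-one (C6 epimers) | CN(CC1[C@@H](C(=C)C)CC[C@@](C)(O)C1=O)c1ccccc1 | intermediate
7 | (2R,5R)-2-hydroxy-2-methyl-6-methylidene-5-(prop-1-en-2-yl)cyclohexan-1-one | C=C1[C@@H](C(=C)C)CC[C@@](C)(O)C1=O | intermediate
8 | 2-methoxybuta-1,3-diene | C=CC(=C)OC | starting material
9 | acrylonitrile (prop-2-enenitrile) | C=CC#N | starting material
10 | 4-methoxycyclohex-3-ene-1-carbonitrile (racemic) | N#CC1CCC(OC)=CC1 | intermediate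
11 | 4-oxocyclohexane-1-carbonitrile | N#CC1CCC(=O)CC1 | intermediate
12 | (3R)-3-bromo-4-oxocyclohexane-1-carbonitrile (C1 epimers) | N#CC1CCC(=O)[C@H](Br)C1 | intermediate
13 | (3R,4S)-3-bromo-4-hydroxy-4-methylcyclohexane-1-carbonitrile (C1 epimers) | N#CC1CC[C@](C)(O)[C@H](Br)C1 | intermediate
14 | (1S,2R)-2-bromo-4-(iminomethyl)-1-methylcyclohexan-1-ol (C4 epimers) | N=CC1CC[C@](C)(O)[C@H](Br)C1 | intermediate
15 | (3R,4S)-3-bromo-4-hydroxy-4-methylcyclohexane-1-carbaldehyde (C1 epimers) | O=CC1CC[C@](C)(O)[C@H](Br)C1 | intermediate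
16 | (2R,5S)-6-{2-[(3R,4S)-3-bromo-4-hydroxy-4-methylcyclohexyl]-2-oxoethyl}-2-hydroxy-2-methyl-5-(prop-1-en-2-yl)cyclohexan-1-one (epimers at C6 and at cyclohexyl C1) | O=C(CC1[C@@H](C(=C)C)CC[C@@](C)(O)C1=O)C1CC[C@](C)(O)[C@H](Br)C1 | intermediate
17 | (2R,5S,6R)-6-{2-[(1R,3R,4S)-3-bromo-4-hydroxy-4-methylcyclohexyl]-2-oxoethyl}-2-hydroxy-2-methyl-5-(prop-1-en-2-yl)cyclohexan-1-one | O=C(C[C@@H]1[C@@H](C(=C)C)CC[C@@](C)(O)C1=O)[C@@H]1CC[C@](C)(O)[C@H](Br)C1 | intermediate
18 | 1-[(1R,3R,4S)-3-bromo-4-hydroxy-4-methylcyclohexyl]-2-[(1R,2R,3R,6S)-2,3-dihydroxy-3-methyl-6-(prop-1-en-2-yl)cyclohexyl]ethan-1-one | O=C(C[C@@H]1[C@@H](C(=C)C)CC[C@@](C)(O)[C@@H]1O)[C@@H]1CC[C@](C)(O)[C@H](Br)C1 | intermediate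
19 | (1R,2R,3R,4S)-3-{2-[(1R,3R,4S)-3-bromo-4-hydroxy-4-methylcyclohexyl]prop-2-en-1-yl}-1-methyl-4-(prop-1-en-2-yl)cyclohexane-1,2-diol | C=C(C[C@@H]1[C@@H](C(=C)C)CC[C@@](C)(O)[C@@H]1O)[C@@H]1CC[C@](C)(O)[C@H](Br)C1 | target

**Step count:** 10 steps in total. The longest linear sequence is 7 steps (steps 4 to 10); the ring A branch is 3 steps (steps 1 to 3).

**The three steps most likely to fail, with fallbacks**

Step 8 is the riskiest. The secondary acyl radical can lose CO before it adds, and the photocatalyst can also abstract the doubly allylic C5–H of 7. The fallback sets out from 15. The aldehyde is converted with ethane-1,2-diol and pyridinium p-toluenesulfonate (benzene, reflux) into the acetal (1S,2R)-2-bromo-4-(1,3-dioxolan-2-yl)-1-methylcyclohexan-1-ol F1. Hydrogen abstraction from its acetal C–H under the same photocatalyst gives a dioxolan-2-yl radical, a masked acyl radical that cannot decarbonylate. This radical adds to 7 to give the mono-ketal (2R,5S)-6-({2-[(3R,4S)-3-bromo-4-hydroxy-4-methylcyclohexyl]-1,3-dioxolan-2-yl}methyl)-2-hydroxy-2-methyl-5-(prop-1-en-2-yl)cyclohexan-1-one F2. Hydrolysis with 1 M HCl in THF frees the ketone, and the route is rejoined at 16, which is equilibrated with DBU to 17 as in step 8.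

Step 2 can give the wrong regiochemistry (oxidation at C6), over-oxidation, or a poor ratio at C2. The fallback sets out from 3. TMSCl, NaI and Et3N in MeCN give the more substituted enol silane trimethyl{[(5S)-2-methyl-5-(prop-1-en-2-yl)cyclohex-1-en-1-yl]oxy}silane F3. Rubottom oxidation with mCPBA (NaHCO3, CH2Cl2, −20 °C), which epoxidises the electron-rich enol ether in preference to the isopropenyl group, gives the silyloxy ketone (2R,5S)-2-methyl-5-(prop-1-en-2-yl)-2-[(trimethylsilyl)oxy]cyclohexan-1-one F4. Treatment with 1 M HCl in THF returns to the route at 5.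

Step 9 depends on hydride delivery through a five-membered array from a hindered tertiary hydroxyl; it may be slow or may give the cis-diol. The fallback sets out from 17 and reverses the order of the last two operations. Takai–Lombardo methylenation (Zn, CH2Br2, TiCl4) of the less hindered linking ketone gives (2R,5S,6R)-6-{2-[(1R,3R,4S)-3-bromo-4-hydroxy-4-methylcyclohexyl]prop-2-en-1-yl}-2-hydroxy-2-methyl-5-(prop-1-en-2-yl)cyclohexan-1-one F5. Its only ketone is then reduced with LiBH(sBu)3 (THF, −78 °C), which attacks from the equatorial direction to give the axial alcohol, and the route is rejoined at 19.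

**Further compounds**

F1 | step 8 | (1S,2R)-2-bromo-4-(1,3-dioxolan-2-yl)-1-methylcyclohexan-1-ol (C4 epimers) | C1COC(O1)C1CC[C@](C)(O)[C@H](Br)C1
F2 | step 8 | (2R,5S)-6-({2-[(3R,4S)-3-bromo-4-hydroxy-4-methylcyclohexyl]-1,3-dioxolan-2-yl}methyl)-2-hydroxy-2-methyl-5-(prop-1-en-2-yl)cyclohexan-1-one (epimers at C6 and at cyclohexyl C1) | C1COC(O1)(CC1[C@@H](C(=C)C)CC[C@@](C)(O)C1=O)C1CC[C@](C)(O)[C@H](Br)C1
F3 | step 2 | trimethyl{[(5S)-2-methyl-5-(prop-1-en-2-yl)cyclohex-1-en-1-yl]oxy}silane | CC1=C(O[Si](C)(C)C)C[C@@H](C(C)=C)CC1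
F4 | step 2 | (2R,5S)-2-methyl-5-(prop-1-en-2-yl)-2-[(trimethylsilyl)oxy]cyclohexan-1-one | C1[C@@H](C(=C)C)CC[C@@](C)(O[Si](C)(C)C)C1=O
F5 | step 9 | (2R,5S,6R)-6-{2-[(1R,3R,4S)-3-bromo-4-hydroxy-4-methylcyclohexyl]prop-2-en-1-yl}-2-hydroxy-2-methyl-5-(prop-1-en-2-yl)cyclohexan-1-one | C=C(C[C@@H]1[C@@H](C(=C)C)CC[C@@](C)(O)C1=O)[C@@H]1CC[C@](C)(O)[C@H](Br)C1
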